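**Plan**
- Retrosynthetic cuts: first the angelate C–O bond; then the C4 benzyl group is traced back to an exocyclic benzylidene and the C3 hydroxymethyl group to a geminal diester; the ring (O1, C2, C3, C4, C5) is finally cut at O1–C2 and C3–C4, and the exocyclic carbon is cut from its arene.
- Enabling feature: O1–C5–C4 plus the exocyclic benzylic carbon is a propargyl alcohol unit; C2–C3 with the carbon branch on C3 is a benzylidene malonate, electrophilic at C2 and a soft carbanion at C3 once O1 has added; the benzyl arene can come from an aryl iodide.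
- Forward order: Knoevenagel condensation; one-flask assembly of the only ring (three skeletal bonds); dealkoxycarbonylation; ester reduction; alkene hydrogenation; esterification.
- Stereochemistry: C2 from a chiral palladium catalyst that selects between the reversibly formed oxa-Michael adducts; C3 by equilibration trans to the C2 aryl group; C4 by hydrogenation on the face away from the C3 substituent; the Z angelate is bought and carried in unchanged.

Key step: step 2

Assumption: the sense of induction of the ligand cannot be predicted with confidence; its enantiomer is chosen to deliver the (2R) diester.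

**Step 1**
Reactants: 1 3,4-dimethoxybenzaldehyde; 2 dimethyl malonate
Product: 3 dimethyl 2-(3,4-dimethoxybenzylidene)malonate
Conditions: piperidine (0.1 equiv), AcOH (0.1 equiv), toluene, reflux, Dean–Stark trap
Reagents that add atoms: none
Why: Knoevenagel condensation through the iminium ion of the aldehyde, driven to completion by azeotropic removal of water; the two ester groups are identical, so no alkene isomers arise.

**Step 2**
Reactants: 3 dimethyl 2-(3,4-dimethoxybenzylidene)malonate; 4 propargyl alcohol (prop-2-yn-1-ol); 5 4-iodo-1,2-dimethoxybenzene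
Product: 8 dimethyl (2R,4Z)-4-(3,4-dimethoxybenzylidene)-2-(3,4-dimethoxyphenyl)dihydrofuran-3,3(2H)-dicarboxylate, via lithium prop-2-yn-1-olate 6 (not isolated), via lithium malonate adduct 7 (not isolated)
Conditions: 4, n-BuLi (1.0 equiv), THF, 0 °C; then 3, 5, Pd2(dba)3 (2.5 mol%), DTBM-SEGPHOS [5,5'-bis[bis(3,5-di-tert-butyl-4-methoxyphenyl)phosphino]-4,4'-bi-1,3-benzodioxole] (6 mol%, the antipode found to give 2R in a two-run screen), DMSO–THF, rt
Reagents that add atoms: none
Why: Proposed new method: alkoxide 6 adds reversibly to the benzylidene malonate 3 (O1–C2) to give the malonate carbanion 7; oxidative addition of 5 to the zerovalent palladium–bisphosphine complex gives an arylpalladium iodide which, after loss of iodide in the polar medium, binds the alkyne of 7, the malonate carbon attacks the internal alkyne carbon from the side opposite palladium (C3–C4), and reductive elimination from the vinylpalladium species joins the aryl group to the exocyclic carbon and returns zerovalent palladium. The closest known reaction type is the racemic three-component coupling of lithium propargyl alkoxides, alkylidene malonates and aryl iodides under a zerovalent palladium–triphenylphosphine catalyst; only the chiral ligand and the enantiocontrol asked of it are new. The ring closes in the 5-exo-dig mode, since the three-atom link C2–O1–C5 between carbanion and alkyne puts the internal alkyne carbon within reach and the anti attack on the metal-bound alkyne needs no strained geometry. C2, the only new stereocentre, would be set by the ligand in a dynamic kinetic resolution: the two C2 epimers of 7 interconvert by retro-oxa-Michael reaction and re-addition faster than they cyclise, and in one of the two diastereomeric ring-closing transition states the C2 aryl group is expected to run into the bulky P-aryl groups on the phosphorus cis to the bound alkyne. The step needs anti addition across the alkyne, which outer-sphere attack of the soft, doubly stabilised carbanion secures and which places the new aryl group trans to C3 (Z alkene), and it needs a reversible oxa-Michael addition, which the two ester groups secure.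

**Step 3**
Reactants: 8 dimethyl (2R,4Z)-4-(3,4-dimethoxybenzylidene)-2-(3,4-dimethoxyphenyl)dihydrofuran-3,3(2H)-dicarboxylate
Product: 9 methyl (2S,3S,4Z)-4-(3,4-dimethoxybenzylidene)-2-(3,4-dimethoxyphenyl)tetrahydrofuran-3-carboxylate
Conditions: LiCl (3 equiv), H2O (2 equiv), DMSO, 140 °C
Reagents that add atoms: none
Why: Krapcho dealkoxycarbonylation (chloride demethylates one ester by SN2 attack, the carboxylate loses CO2 and water protonates C3); the C3 proton, activated by the ester and the neighbouring alkene, exchanges in the hot medium, so the ester should settle trans to the C2 aryl group (3S), while the ring stays closed because expulsion of O1 from the C3 carbanion would be the stereoelectronically disfavoured reverse of a 5-endo-trig closure.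

**Step 4**
Reactants: 9 methyl (2S,3S,4Z)-4-(3,4-dimethoxybenzylidene)-2-(3,4-dimethoxyphenyl)tetrahydrofuran-3-carboxylate
Product: 10 [(2S,3R,4Z)-4-(3,4-dimethoxybenzylidene)-2-(3,4-dimethoxyphenyl)tetrahydrofuran-3-yl]methanol
Conditions: LiAlH4, THF, −20 to 0 °C
Reagents that add atoms: none
Why: Hydride reduction of the ester to the primary alcohol; at low temperature addition to the carbonyl group outruns deprotonation at C3, so the C3 configuration and the position of the alkene are retained (the descriptor changes from 3S to 3R only through the priority rules).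

**Step 5**
Reactants: 10 [(2S,3R,4Z)-4-(3,4-dimethoxybenzylidene)-2-(3,4-dimethoxyphenyl)tetrahydrofuran-3-yl]methanol
Product: 11 [(2S,3R,4R)-4-(3,4-dimethoxybenzyl)-2-(3,4-dimethoxyphenyl)tetrahydrofuran-3-yl]methanol
Conditions: H2 (1 atm), 10% Pd/C, EtOAc, rt
Reagents that add atoms: none
Why: Heterogeneous catalytic hydrogenation of the trisubstituted, aryl-conjugated alkene; the catalyst surface should meet C4 on the ring face opposite the adjacent C3 hydroxymethyl group (the C2 aryl group, one ring atom further away, shields the other face less), so the new C4–H is trans and the benzyl group cis to the C3 substituent (4R), and the neutral, low-pressure conditions are chosen to spare the benzylic C2–O1 bond.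

**Step 6**
Reactants: 11 [(2S,3R,4R)-4-(3,4-dimethoxybenzyl)-2-(3,4-dimethoxyphenyl)tetrahydrofuran-3-yl]methanol; 12 angelic acid [(2Z)-2-methylbut-2-enoic acid]
Product: 13 leoligin, [(2S,3R,4R)-4-(3,4-dimethoxybenzyl)-2-(3,4-dimethoxyphenyl)tetrahydrofuran-3-yl]methyl (2Z)-2-methylbut-2-enoate
Conditions: PPh3, DIAD, THF, 0 °C to rt
Reagents that add atoms: none
Why: Mitsunobu esterification: the primary alcohol is activated as its alkoxyphosphonium ion and displaced by the angelate anion, so the acid never passes through an activated acyl derivative in which its Z alkene could isomerise to the tiglate, and no stereocentre takes part.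

**Compound list**
1 | 3,4-dimethoxybenzaldehyde | COc1ccc(C=O)cc1OC | starting material
2 | dimethyl malonate | COC(=O)CC(=O)OC | starting material
3 | dimethyl 2-(3,4-dimethoxybenzylidene)malonate | COC(=O)C(=Cc1ccc(OC)c(OC)c1)C(=O)OC | intermediate
4 | propargyl alcohol (prop-2-yn-1-ol) | C#CCO | starting material
5 | 4-iodo-1,2-dimethoxybenzene | COc1ccc(I)cc1OC | starting material
6 | lithium prop-2-yn-1-olate | [Li+].[O-]CC#C | intermediate
7 | lithium salt of dimethyl 2-[(3,4-dimethoxyphenyl)(prop-2-yn-1-yloxy)methyl]malonate (carbanion at the malonate carbon; both C2 epimers, interconverting) | [Li+].COC(=O)[C-](C(=O)OC)C(OCC#C)c1ccc(OC)c(OC)c1 | intermediate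
8 | dimethyl (2R,4Z)-4-(3,4-dimethoxybenzylidene)-2-(3,4-dimethoxyphenyl)dihydrofuran-3,3(2H)-dicarboxylate | COC(=O)C1(C(=O)OC)/C(=C/c2ccc(OC)c(OC)c2)CO[C@@H]1c1ccc(OC)c(OC)c1 | intermediate
9 | methyl (2S,3S,4Z)-4-(3,4-dimethoxybenzylidene)-2-(3,4-dimethoxyphenyl)tetrahydrofuran-3-carboxylate | COC(=O)[C@H]1/C(=C/c2ccc(OC)c(OC)c2)CO[C@@H]1c1ccc(OC)c(OC)c1 | intermediate
10 | [(2S,3R,4Z)-4-(3,4-dimethoxybenzylidene)-2-(3,4-dimethoxyphenyl)tetrahydrofuran-3-yl]methanol | OC[C@H]1/C(=C/c2ccc(OC)c(OC)c2)CO[C@@H]1c1ccc(OC)c(OC)c1 | intermediate
11 | [(2S,3R,4R)-4-(3,4-dimethoxybenzyl)-2-(3,4-dimethoxyphenyl)tetrahydrofuran-3-yl]methanol | OC[C@H]1[C@@H](Cc2ccc(OC)c(OC)c2)CO[C@@H]1c1ccc(OC)c(OC)c1 | intermediate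
12 | angelic acid, (2Z)-2-methylbut-2-enoic acid | C/C=C(/C)C(=O)O | starting material
13 | leoligin | C/C=C(/C)C(=O)OC[C@H]1[C@@H](Cc2ccc(OC)c(OC)c2)CO[C@@H]1c1ccc(OC)c(OC)c1 | target

**Count**
Total steps: 6. Longest linear sequence: 6 steps (1 → 3 → 8 → 9 → 10 → 11 → 13).

**Steps most likely to fail**

1. Step 2 (the step that carries the label). The catalyst may fail to distinguish the two interconverting epimers of 7, so that the ring closes with little enantioselectivity. The bulky ligand may also slow ring closure until direct arylation of the alkyne competes. The fallback uses known chemistry, sets out from 3 (with 4 and 5) and comes back at 10. The coupling is run without a chiral ligand, with PdCl2(PPh3)2 reduced in the flask to zerovalent palladium by n-BuLi (THF–DMSO, rt). This should give 8 together with its mirror image, the (2S)-diester F1. Steps 3 and 4 applied to this racemate lead through 9 and the (2R,3R)-ester F2 to 10 and the (2R,3S)-alcohol F3. Acylation with (1S)-camphanic chloride (pyridine, DMAP, CH2Cl2) turns the two alcohols into the (2S,3R)-camphanate F4 and the (2R,3S)-camphanate F5. These diastereomers are to be separated by crystallisation or chromatography on silica gel. Methanolysis of F4 (K2CO3, MeOH, rt) returns 10 as a single enantiomer.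

2. Step 3. In the hot, weakly basic medium the exocyclic double bond may migrate into conjugation with the ester, which would also erase control at C3. Equilibration at C3 may also stay incomplete. The fallback sets out from 8 and comes back at 9. Saponification of one ester with KOH (1.1 equiv) in aqueous methanol–THF at room temperature gives, after acidification, the half-acid F6. It is drawn with the carboxyl group trans to the C2 aryl group, the less shielded ester being the one expected to react. Warming F6 in toluene at about 100 °C lets the malonic half-acid lose CO2 through its cyclic, hydrogen-bonded transition state under neutral conditions, so that C3 is protonated without a free dienolate in a basic medium. A trace of DBU at room temperature then settles C3 trans to the aryl group and gives 9.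

3. Step 5. Hydrogen may be delivered to the wrong face, since the free hydroxyl group can anchor the substrate to the metal. The double bond may also migrate on the catalyst, or the benzylic C2–O1 bond may be hydrogenolysed. The fallback sets out from 10 and comes back at 11. The alcohol is silylated (TBDPSCl, imidazole, DMF) to the tert-butyldiphenylsilyl ether F7. Its bulky silyloxymethyl group shields the lower face more firmly and cannot bind to the metal. Hydrogenation over 5% Rh/Al2O3 (H2 1 atm, EtOAc), a catalyst with little tendency towards benzylic C–O cleavage or alkene migration, should give the saturated silyl ether F8. TBAF in THF then returns 11.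

**Further compounds**
F1 | step 2 | dimethyl (2S,4Z)-4-(3,4-dimethoxybenzylidene)-2-(3,4-dimethoxyphenyl)dihydrofuran-3,3(2H)-dicarboxylate (mirror image of 8) | COC(=O)C1(C(=O)OC)/C(=C/c2ccc(OC)c(OC)c2)CO[C@H]1c1ccc(OC)c(OC)c1
F2 | step 2 | methyl (2R,3R,4Z)-4-(3,4-dimethoxybenzylidene)-2-(3,4-dimethoxyphenyl)tetrahydrofuran-3-carboxylate (mirror image of 9) | COC(=O)[C@@H]1/C(=C/c2ccc(OC)c(OC)c2)CO[C@H]1c1ccc(OC)c(OC)c1
F3 | step 2 | [(2R,3S,4Z)-4-(3,4-dimethoxybenzylidene)-2-(3,4-dimethoxyphenyl)tetrahydrofuran-3-yl]methanol (mirror image of 10) | OC[C@@H]1/C(=C/c2ccc(OC)c(OC)c2)CO[C@H]1c1ccc(OC)c(OC)c1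
F4 | step 2 | [(2S,3R,4Z)-4-(3,4-dimethoxybenzylidene)-2-(3,4-dimethoxyphenyl)tetrahydrofuran-3-yl]methyl (1S,4R)-4,7,7-trimethyl-3-oxo-2-oxabicyclo[2.2.1]heptane-1-carboxylate | CC1(C)[C@@]2(C)CC[C@]1(C(=O)OC[C@H]3/C(=C/c4ccc(OC)c(OC)c4)CO[C@@H]3c3ccc(OC)c(OC)c3)OC2=O
F5 | step 2 | [(2R,3S,4Z)-4-(3,4-dimethoxybenzylidene)-2-(3,4-dimethoxyphenyl)tetrahydrofuran-3-yl]methyl (1S,4R)-4,7,7-trimethyl-3-oxo-2-oxabicyclo[2.2.1]heptane-1-carboxylate | CC1(C)[C@@]2(C)CC[C@]1(C(=O)OC[C@@H]3/C(=C/c4ccc(OC)c(OC)c4)CO[C@H]3c3ccc(OC)c(OC)c3)OC2=O
F6 | step 3 | (2R,3R,4Z)-4-(3,4-dimethoxybenzylidene)-2-(3,4-dimethoxyphenyl)-3-(methoxycarbonyl)tetrahydrofuran-3-carboxylic acid | OC(=O)[C@@]1(C(=O)OC)/C(=C/c2ccc(OC)c(OC)c2)CO[C@@H]1c1ccc(OC)c(OC)c1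
F7 | step 5 | tert-butyl{[(2S,3R,4Z)-4-(3,4-dimethoxybenzylidene)-2-(3,4-dimethoxyphenyl)tetrahydrofuran-3-yl]methoxy}diphenylsilane | CC(C)(C)[Si](OC[C@H]1/C(=C/c2ccc(OC)c(OC)c2)CO[C@@H]1c1ccc(OC)c(OC)c1)(c1ccccc1)c1ccccc1
F8 | step 5 | tert-butyl{[(2S,3R,4R)-4-(3,4-dimethoxybenzyl)-2-(3,4-dimethoxyphenyl)tetrahydrofuran-3-yl]methoxy}diphenylsilane | CC(C)(C)[Si](OC[C@H]1[C@@H](Cc2ccc(OC)c(OC)c2)CO[C@@H]1c1ccc(OC)c(OC)c1)(c1ccccc1)c1ccccc1
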